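common to all: left-handed substrate 0.59 M; right-handed substrate 0.59 M; precatalyst 7.1 mM

| run | reagent | remark | time |
|---|---|---|---|
| Tuesday's | 0.44 M | run made earlier |  |
| Wednesday's | 1.8 M | run made earlier |  |
| flask | 0.885 M |  | 2.5 d |

| run | time / h | left-handed substrate / % | right-handed substrate / % |
|---|---|---|---|
| Tuesday's | 10.0 | 39.4 | 49.3 |
| Tuesday's | 20.0 | 39.1 | 48.5 |
| Tuesday's | 25.0 | 39.2 | 49.6 |
| Tuesday's | 40.0 | 38.9 | 48.7 |
| Wednesday's | 5.00 | 23.4 | 46.6 |
| Wednesday's | 12.0 | 17.5 | 45.6 |
| Wednesday's | 25.0 | 17.7 | 45.4 |
| Wednesday's | 40.0 | 17.7 | 45.2 |

(readings scatter by 0.3 percentage points)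

- free catalyst is single-handed; left-handed substrate and right-handed substrate are mirror images of each other, charged as a racemate, each of them at the stated concentration
- the earlier runs were read with a standard deviation of 0.3 percentage points
- an excess is the difference of the two amounts in percent of their sum
- an excess is below zero if the other one leads

* part of the left-handed substrate and right-handed substrate charged together that has reacted at 2.5 d
* excess of left-handed product over right-handed product in the product at 2.5 d
* excess of right-handed substrate over left-handed substrate among what is left of the two at 2.5 d

**Stopped runs.** Wednesday's run, charged with more reagent than Tuesday's, ends with less left-handed substrate. Yet at 40.0 h, counting one reagent per substrate reacted, Tuesday's run still holds 0.294 M and Wednesday's 1.36 M, so neither stops for want of reagent.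

**Two amounts.** Suppose the rate is first order in reagent and in a catalyst whose life does not depend on reagent. Then two amounts stay tied: the progress, the logarithm of charged over remaining left-handed substrate, and the mean reagent, halfway between charge and end. Their ratio reads 0.684 M⁻¹ on Tuesday and 0.657 M⁻¹ on Wednesday. The mean, 0.671 M⁻¹, is the catalyst dose: progress per unit of mean reagent over the catalyst's working life.

**Own reckoning.** Wednesday's selectivity factor reads 10.3. In the flask, balance and dose are solved together: mean reagent goes from 0.736 M on a first pass to 0.756 M. That gives progress 0.507, conversion 22.3% and substrate excess 22.5%. Neither run read any product, so this reckoning commits to no figure for the product excess.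

**The forecast.** It says “the catalyst dies, and well before 2.5 d” and gives 22% reacted, product excess 79.1% and substrate excess 22.3%.

**The flask.** It gives 22.1% reacted, product excess 0% and substrate excess 23.0%.

    free catalyst → spent catalyst (k = 0.00880 min⁻¹)
    reagent + free catalyst + right-handed substrate → free catalyst + right-handed product (k = 0.0730 M⁻² min⁻¹)
    precatalyst → free catalyst (k = 0.00710 min⁻¹)
    reagent + free catalyst + left-handed substrate → free catalyst + left-handed product (k = 0.860 M⁻² min⁻¹)
    left-handed product ⇌ right-handed product (k = 0.00420 min⁻¹)

Left-handed and right-handed product stand at 11.1% and 11.1% in the flask at 2.50 d, where their relaxation half-life of 0.0573 d is short against 2.5 d. The flask's own ratio of progress to mean reagent is 0.678 M⁻¹, beside the dose of 0.671 M⁻¹ read from the runs. The neighbouring flask, charged with 0.53 M of reagent, keeps 74% of its left-handed substrate and 68% of its reagent, and its ratio is 0.676 M⁻¹. That neighbouring flask ends with 14.3% reacted and a substrate excess of 13.8%.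

The numbers in the tables come from a simulation for an exercise; scatter was added.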